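**Strategy**

Ring B (the seven-membered ring, C1–C7; C1 carries the exocyclic methylene, C4 the side chain, C5 the hydroxyl, C6/C7 are the fusion carbons) is cut at C1–C2 and C5–C6. Both bonds, the ring and the cis C5/C6 pair arise in one rhodium-carbenoid cyclopropanation/divinylcyclopropane Cope cascade between cyclopentadienyl diazoacetate 6, which is all of ring A (C6–C10) from (R)-linalool, and silyl dienol ether 16, which is C2–C5 with the complete side chain. The step exploits the latent 1,4-diene of ring B: the exocyclic carbon enters as the ester on C1, C5–O as the enol ether, and the C3=C4 and C1=C7 alkenes left behind are then reduced from the convex face.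

Key step: step 12

Atom labels used below: ring B = C1 (bears exocyclic C16), C2, C3, C4 (bears the side chain), C5 (carbinol), C6, C7; ring A = C6, C7, C8=C9, C10 (methyl carbinol); side chain = C11 (CHMe), C12, C13 (CH–O), C14=C15. TBS = tert-butyldimethylsilyl, TES = triethylsilyl. Stereodescriptors on bicyclic compounds refer to these labels.

Assumption: Rh2(S-DOSP)4 is taken as the catalyst enantiomer that leads to the (5R,6R) series, by extrapolation from the (1R,2S)-cyclopropanes that Rh2(S-DOSP)4 gives with styrene and aryldiazoacetates; if the sense of induction is the reverse, the enantiomeric catalyst is used.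

**Fragment A: diazo ester 6**

Step 1
Reactants: 1 (R)-linalool
Product: 2 (1R)-1-methylcyclopent-2-en-1-ol
Conditions: second-generation Grubbs catalyst RuCl2(=CHPh)(PCy3)(H2IMes) (0.5 mol%), CH2Cl2, 40 °C
Reagents that add atoms: none
Why: Ring-closing metathesis of the 1,6-diene unit, accelerated by the allylic hydroxyl, expels 2-methylpropene and carries the tertiary carbinol stereocentre (future C10) from the chiral pool unchanged.

Step 2
Reactants: 2 (1R)-1-methylcyclopent-2-en-1-ol
Product: 3 tert-butyldimethyl{[(1R)-1-methylcyclopent-2-en-1-yl]oxy}silane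
Conditions: TBSOTf, 2,6-lutidine, CH2Cl2, −78 to 0 °C
Reagents that add atoms: tert-butyldimethylsilyl trifluoromethanesulfonate, CC(C)(C)[Si](C)(C)OS(=O)(=O)C(F)(F)F
Why: Silyl triflate silylation of the hindered tertiary allylic alcohol protects it against oxidative 1,3-transposition in the next step and touches no stereocentre.

Step 3
Reactants: 3 tert-butyldimethyl{[(1R)-1-methylcyclopent-2-en-1-yl]oxy}silane
Product: 4 (4R)-4-(TBS-oxy)-4-methylcyclopent-2-en-1-one
Conditions: CrO3, 3,5-dimethylpyrazole, CH2Cl2, −20 °C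
Reagents that add atoms: chromium trioxide, O=[Cr](=O)=O
Why: Allylic C–H oxidation with the CrO3–3,5-dimethylpyrazole complex converts the only allylic methylene (the other allylic position is the quaternary carbinol carbon) into the enone carbonyl, the future C7.

Step 4
Reactants: 4 (4R)-4-(TBS-oxy)-4-methylcyclopent-2-en-1-one
Product: 5 methyl 2-[(4R)-4-(TBS-oxy)-4-methylcyclopent-2-en-1-ylidene]acetate (E/Z mixture)
Conditions: LiN(i-Pr)2, methyl (trimethylsilyl)acetate, THF, −78 °C; then 4, −78 °C to rt
Reagents that add atoms: methyl 2-(trimethylsilyl)acetate, COC(=O)C[Si](C)(C)C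
Why: Peterson olefination, in which the α-silyl ester enolate adds 1,2 to the enone and the β-silyl alkoxide eliminates to the dienoate, whose alkene geometry is irrelevant because step 5 erases it.

Step 5
Reactants: 5 methyl 2-[(4R)-4-(TBS-oxy)-4-methylcyclopent-2-en-1-ylidene]acetate
Product: 6 methyl 2-diazo-2-[(3S)-3-(TBS-oxy)-3-methylcyclopenta-1,4-dien-1-yl]acetate
Conditions: 4-acetamidobenzenesulfonyl azide, DBU, MeCN, 0 °C to rt; used cold and promptly
Reagents that add atoms: 4-acetamidobenzenesulfonyl azide, CC(=O)Nc1ccc(cc1)S(=O)(=O)N=[N+]=[N-]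
Why: Regitz-type diazo transfer through the extended enolate (γ-deprotonation at the ring CH2) installs the diazo group at the α-carbon with deconjugation into the ring, giving a cyclopentadiene that cannot undergo 1,5-hydrogen shifts because its sp3 carbon is quaternary.

**Fragment B: diene 16**

Step 6
Reactants: 7 (3R)-5-methoxy-3-methyl-5-oxopentanoic acid [(R)-methyl hydrogen 3-methylglutarate]
Product: 9 methyl (3R)-3,7-dimethyl-5-oxooct-6-enoate, via acid chloride 8 (not isolated)
Conditions: (COCl)2, cat. DMF, CH2Cl2, 0 °C to rt; concentrate; then (2-methylprop-1-enyl)MgBr, CuI (10 mol%), THF, −78 °C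
Reagents that add atoms: (2-methylprop-1-en-1-yl)magnesium bromide, CC(C)=C[Mg]Br
Why: Copper-catalysed acylation of the organomagnesium reagent by the acid chloride is faster than attack on the methyl ester or on the hindered β,β-disubstituted enone formed, and the C11 stereocentre from the chiral pool is untouched.

Step 7
Reactants: 9 methyl (3R)-3,7-dimethyl-5-oxooct-6-enoate
Product: 10 methyl (3R,5R)-5-hydroxy-3,7-dimethyloct-6-enoate
Conditions: (S)-2-methyl-CBS-oxazaborolidine (20 mol%), catecholborane, toluene, −78 °C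
Reagents that add atoms: none
Why: Corey–Bakshi–Shibata reduction with the alkenyl group as the large substituent delivers hydride to one carbonyl face under catalyst control and sets C13 as R.

Step 8
Reactants: 10 methyl (3R,5R)-5-hydroxy-3,7-dimethyloct-6-enoate
Product: 11 methyl (3R,5R)-5-(TBS-oxy)-3,7-dimethyloct-6-enoate
Conditions: TBSCl, imidazole, DMF, 0 °C to rt (directly after step 7)
Reagents that add atoms: tert-butyldimethylsilyl chloride, CC(C)(C)[Si](C)(C)Cl
Why: Silylation with the chloride and imidazole protects the secondary allylic alcohol before it can lactonise onto the ester and changes no stereocentre.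

Step 9
Reactants: 11 methyl (3R,5R)-5-(TBS-oxy)-3,7-dimethyloct-6-enoate
Product: 12 (3R,5R)-5-(TBS-oxy)-3,7-dimethyloct-6-enal
Conditions: i-Bu2AlH (1.05 equiv), CH2Cl2, −78 °C; aqueous potassium sodium tartrate
Reagents that add atoms: none
Why: Low-temperature partial reduction of the methyl ester stops at the tetrahedral aluminium hemiacetal, which releases the aldehyde on work-up.

Step 10
Reactants: 12 (3R,5R)-5-(TBS-oxy)-3,7-dimethyloct-6-enal
Product: 15 (2E)-2-[(2R,4R)-4-(TBS-oxy)-6-methylhept-5-en-2-yl]but-2-enal, via N-cyclohexyl imine 13 (not isolated), via hydroxy imine 14 (not isolated)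
Conditions: cyclohexylamine, 4 Å molecular sieves, Et2O, rt; LiN(i-Pr)2, THF, −78 °C; acetaldehyde, −78 °C; then aqueous oxalic acid, rt
Reagents that add atoms: acetaldehyde, CC=O
Why: Directed aldol condensation, in which the lithiated imine adds to acetaldehyde and acidic hydrolysis with dehydration gives the α-branched enal as the thermodynamically preferred E isomer without touching C11 or C13.

Step 11
Reactants: 15 (2E)-2-[(2R,4R)-4-(TBS-oxy)-6-methylhept-5-en-2-yl]but-2-enal
Product: 16 triethyl{[(1Z)-2-[(2R,4R)-4-(TBS-oxy)-6-methylhept-5-en-2-yl]buta-1,3-dien-1-yl]oxy}silane (silyloxy group trans to the vinyl group)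
Conditions: Et3SiOTf, Et3N, Et2O, 0 °C
Reagents that add atoms: triethylsilyl trifluoromethanesulfonate, CC[Si](CC)(CC)OS(=O)(=O)C(F)(F)F
Why: O-Silylation of the enal and γ-deprotonation from its s-trans conformer (silyl dienol ether formation) place the silyloxy group trans to the vinyl group, the geometry the Cope step needs.

**Union and endgame**

Step 12
Reactants: 6 methyl 2-diazo-2-[(3S)-3-(TBS-oxy)-3-methylcyclopenta-1,4-dien-1-yl]acetate; 16 silyl dienol ether
Product: 18 bicyclic dienoate (methyl ester C16 on C1; C1=C7, C8=C9, C3=C4; 5-OTES cis to the C6–C10 bond; 10-OTBS, 13-OTBS; 5R,6R,10S,11R,13R), via cis-divinylcyclopropane 17 (not isolated)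
Conditions: Rh2(S-DOSP)4 {dirhodium tetrakis[(S)-N-(4-dodecylbenzenesulfonyl)prolinate]} (1 mol%), hexanes, slow addition of 6 (1.5 equiv) to 16 at −40 °C, warm to rt, then 60 °C
Reagents that add atoms: none
Why: The rhodium carbenoid from 6 cyclopropanates the unhindered monosubstituted vinyl group of 16 (C1–C2 and, transiently, C1–C3) to the cis-divinylcyclopropane 17, whose boat Cope rearrangement forms C5–C6 and breaks C1–C3. The closest known reaction type is the tandem cyclopropanation/Cope ([4+3]) reaction of vinyldiazoacetates with oxygenated dienes. Ring B is closed as a seven-membered ring by [2+1] addition followed by [3,3]-sigmatropic ring expansion. The boat transition state turns the two outward substituents, the C5 silyloxy group and the ring-A bond C6–C10, into a cis pair at C5/C6, and the catalyst fixes their absolute configuration through the face of cyclopropanation, which in turn makes C5 bond to the face of ring A that carries the small C10 methyl, away from the OTBS group. The step needs site selectivity for the terminal vinyl group over the trisubstituted enol ether and prenyl-type alkenes and carbenoid rather than vinylogous reactivity, secured by the steric demand of the donor/acceptor carbenoid, the hindered C6 terminus and the non-polar solvent.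

Step 13
Reactants: 18 bicyclic dienoate
Product: 19 dienyl alcohol (C16 = CH2OH on C1; otherwise as 18)
Conditions: i-Bu2AlH (2.5 equiv), CH2Cl2, −78 °C; aqueous potassium sodium tartrate
Reagents that add atoms: none
Why: 1,2-Reduction of the hindered conjugated ester by the aluminium hydride gives the primary allylic alcohol and leaves silyl ethers and alkenes untouched.

Step 14
Reactants: 19 dienyl alcohol
Product: 22 exocyclic-methylene TES ether (C1=C16H2, cis-fused H6/H7, C8=C9, C3=C4, 5-OTES; 5R,6R,7S,10S), via sulfonyl hydrazide 20 (not isolated), via allylic diazene 21 (not isolated)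
Conditions: 2-nitrobenzenesulfonylhydrazide, PPh3, diethyl azodicarboxylate, THF, −30 °C, then 23 °C
Reagents that add atoms: none
Why: Mitsunobu displacement by the sulfonyl hydrazide, loss of the sulfinic acid and retro-ene extrusion of N2 from the allylic diazene (reductive 1,3-transposition) move the double bond to the exocyclic position and deliver hydrogen to C7 from the convex face, syn to H6 and away from the body of ring B, so that the ring fusion becomes cis.

Step 15
Reactants: 22 exocyclic-methylene TES ether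
Product: 23 allylic alcohol (5-OH; otherwise as 22)
Conditions: pyridinium p-toluenesulfonate, MeOH/CH2Cl2, 0 °C to rt
Reagents that add atoms: none
Why: Mild acid methanolysis cleaves the secondary triethylsilyl ether much faster than the secondary and tertiary TBS ethers.

Step 16
Reactants: 23 allylic alcohol
Product: 24 enone (C5=O conjugated to C3=C4; 6S,7S,10S)
Conditions: Dess–Martin periodinane, NaHCO3, CH2Cl2, 0 °C
Reagents that add atoms: none
Why: Dess–Martin oxidation of the secondary allylic alcohol gives the enone under buffered, non-epimerising conditions; the C5 stereocentre is given up on purpose and restored in step 18.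

Step 17
Reactants: 24 enone
Product: 25 ketone (C5=O, C4–H set; 4R,6S,7S,10S)
Conditions: [(Ph3P)CuH]6, degassed toluene, H2O (2 equiv), rt
Reagents that add atoms: none
Why: Copper hydride conjugate reduction is chemoselective for the enone over the four isolated alkenes, and protonation at C4 from the convex face (anti to ring A) should place the side chain cis to the C6–C10 bond, the α,α′-cis arrangement that is also expected to be thermodynamically preferred.

Step 18
Reactants: 25 ketone
Product: 26 bis-TBS alcohol (5-OH cis to the side chain and to ring A; 4R,5S,6R,7S,10S)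
Conditions: LiBH(s-Bu)3, THF, −78 to −20 °C
Reagents that add atoms: none
Why: The bulky borohydride should attack the ketone from the convex periphery, opposite both α-substituents, so that the C5 hydroxyl ends cis to the side chain and to ring A (hydrogens at C4–C7 all on one face).

Step 19
Reactants: 26 bis-TBS alcohol
Product: 27 triol (5-OH, 10-OH, 13-OH)
Conditions: n-Bu4NF, THF, 23 to 45 °C
Reagents that add atoms: none
Why: Fluoride cleaves the secondary and the tertiary silyl ether, and nothing in the triol is base-sensitive.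

Step 20
Reactants: 27 triol
Product: 28 target CNP0209568.2
Conditions: Ac2O (1.2 equiv), pyridine, CH2Cl2, 0 °C
Reagents that add atoms: acetic anhydride, CC(=O)OC(C)=O
Why: Acylation should be selective for the unhindered secondary allylic C13 hydroxyl, because the C5 hydroxyl lies on the concave face between two branched carbons and the C10 hydroxyl is tertiary.

**Compound list**

1 | (R)-linalool, (3R)-3,7-dimethylocta-1,6-dien-3-ol | C=C[C@](C)(O)CCC=C(C)C | starting material
2 | (1R)-1-methylcyclopent-2-en-1-ol | C1=C[C@](C)(O)CC1 | intermediate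
3 | tert-butyldimethyl{[(1R)-1-methylcyclopent-2-en-1-yl]oxy}silane | C1=C[C@](C)(O[Si](C)(C)C(C)(C)C)CC1 | intermediate
4 | (4R)-4-(TBS-oxy)-4-methylcyclopent-2-en-1-one | O=C1C=C[C@](C)(O[Si](C)(C)C(C)(C)C)C1 | intermediate
5 | methyl 2-[(4R)-4-(TBS-oxy)-4-methylcyclopent-2-en-1-ylidene]acetate (E/Z mixture) | COC(=O)C=C1C=C[C@](C)(O[Si](C)(C)C(C)(C)C)C1 | intermediate
6 | methyl 2-diazo-2-[(3S)-3-(TBS-oxy)-3-methylcyclopenta-1,4-dien-1-yl]acetate | COC(=O)C(=[N+]=[N-])C1=C[C@@](C)(O[Si](C)(C)C(C)(C)C)C=C1 | intermediate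
7 | (3R)-5-methoxy-3-methyl-5-oxopentanoic acid | COC(=O)C[C@H](C)CC(=O)O | starting material
8 | methyl (3S)-5-chloro-3-methyl-5-oxopentanoate (same spatial arrangement as 7) | COC(=O)C[C@H](C)CC(=O)Cl | intermediate
9 | methyl (3R)-3,7-dimethyl-5-oxooct-6-enoate | COC(=O)C[C@H](C)CC(=O)C=C(C)C | intermediate
10 | methyl (3R,5R)-5-hydroxy-3,7-dimethyloct-6-enoate | COC(=O)C[C@H](C)C[C@H](C=C(C)C)O | intermediate
11 | methyl (3R,5R)-5-(TBS-oxy)-3,7-dimethyloct-6-enoate | COC(=O)C[C@H](C)C[C@H](C=C(C)C)O[Si](C)(C)C(C)(C)C | intermediate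
12 | (3R,5R)-5-(TBS-oxy)-3,7-dimethyloct-6-enal | O=CC[C@H](C)C[C@H](C=C(C)C)O[Si](C)(C)C(C)(C)C | intermediate
13 | N-cyclohexyl imine of 12 | C1CCCCC1N=CC[C@H](C)C[C@H](C=C(C)C)O[Si](C)(C)C(C)(C)C | intermediate
14 | β-hydroxy imine from 13 and acetaldehyde (diastereomer mixture at the two new centres) | CC(O)C(C=NC1CCCCC1)[C@H](C)C[C@H](C=C(C)C)O[Si](C)(C)C(C)(C)C | intermediate
15 | (2E)-2-[(2R,4R)-4-(TBS-oxy)-6-methylhept-5-en-2-yl]but-2-enal | C/C=C(/C=O)[C@H](C)C[C@H](C=C(C)C)O[Si](C)(C)C(C)(C)C | intermediate
16 | triethyl{[(1Z)-2-[(2R,4R)-4-(TBS-oxy)-6-methylhept-5-en-2-yl]buta-1,3-dien-1-yl]oxy}silane | C=C/C(=C/O[Si](CC)(CC)CC)[C@H](C)C[C@H](C=C(C)C)O[Si](C)(C)C(C)(C)C | intermediate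
17 | cis-divinylcyclopropane, methyl (1R,2S)-1-(cyclopentadienyl)-2-(silyloxyalkenyl)cyclopropane-1-carboxylate | COC(=O)[C@]1(C2=C[C@@](C)(O[Si](C)(C)C(C)(C)C)C=C2)C[C@H]1/C(=C/O[Si](CC)(CC)CC)[C@H](C)C[C@H](C=C(C)C)O[Si](C)(C)C(C)(C)C | intermediate
18 | bicyclic dienoate (5R,6R,10S,11R,13R) | COC(=O)C1=C2C=C[C@](C)(O[Si](C)(C)C(C)(C)C)[C@H]2[C@@H](O[Si](CC)(CC)CC)C([C@H](C)C[C@H](C=C(C)C)O[Si](C)(C)C(C)(C)C)=CC1 | intermediate
19 | dienyl alcohol (C16 = CH2OH) | OCC1=C2C=C[C@](C)(O[Si](C)(C)C(C)(C)C)[C@H]2[C@@H](O[Si](CC)(CC)CC)C([C@H](C)C[C@H](C=C(C)C)O[Si](C)(C)C(C)(C)C)=CC1 | intermediate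
20 | N-allyl-N-(2-nitrobenzenesulfonyl)hydrazine from 19 | NN(CC1=C2C=C[C@](C)(O[Si](C)(C)C(C)(C)C)[C@H]2[C@@H](O[Si](CC)(CC)CC)C([C@H](C)C[C@H](C=C(C)C)O[Si](C)(C)C(C)(C)C)=CC1)S(=O)(=O)c1ccccc1[N+](=O)[O-] | intermediate
21 | allylic diazene from 20 | N=NCC1=C2C=C[C@](C)(O[Si](C)(C)C(C)(C)C)[C@H]2[C@@H](O[Si](CC)(CC)CC)C([C@H](C)C[C@H](C=C(C)C)O[Si](C)(C)C(C)(C)C)=CC1 | intermediate
22 | exocyclic-methylene TES ether (5R,6R,7S,10S,11R,13R) | C=C1CC=C([C@H](C)C[C@H](C=C(C)C)O[Si](C)(C)C(C)(C)C)[C@H](O[Si](CC)(CC)CC)[C@H]2[C@@H]1C=C[C@]2(C)O[Si](C)(C)C(C)(C)C | intermediate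
23 | allylic alcohol (5-OH) | C=C1CC=C([C@H](C)C[C@H](C=C(C)C)O[Si](C)(C)C(C)(C)C)[C@H](O)[C@H]2[C@@H]1C=C[C@]2(C)O[Si](C)(C)C(C)(C)C | intermediate
24 | enone (C5=O, C3=C4) | C=C1CC=C([C@H](C)C[C@H](C=C(C)C)O[Si](C)(C)C(C)(C)C)C(=O)[C@H]2[C@@H]1C=C[C@]2(C)O[Si](C)(C)C(C)(C)C | intermediate
25 | ketone (4R,6S,7S,10S,11R,13R) | C=C1CC[C@H]([C@H](C)C[C@H](C=C(C)C)O[Si](C)(C)C(C)(C)C)C(=O)[C@H]2[C@@H]1C=C[C@]2(C)O[Si](C)(C)C(C)(C)C | intermediate
26 | bis-TBS alcohol (4R,5S,6R,7S,10S,11R,13R) | C=C1CC[C@H]([C@H](C)C[C@H](C=C(C)C)O[Si](C)(C)C(C)(C)C)[C@H](O)[C@H]2[C@@H]1C=C[C@]2(C)O[Si](C)(C)C(C)(C)C | intermediate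
27 | triol | C=C1CC[C@H]([C@H](C)C[C@H](C=C(C)C)O)[C@H](O)[C@H]2[C@@H]1C=C[C@]2(C)O | intermediate
28 | CNP0209568.2 | C=C1CC[C@H]([C@H](C)C[C@H](C=C(C)C)OC(C)=O)[C@H](O)[C@H]2[C@@H]1C=C[C@]2(C)O | target

**Step count**

Total: 20 steps. Longest linear sequence: 15 steps (7 to 28, steps 6–20). The fragment A branch is 5 steps before the union.

**Steps most likely to fail**

Step 12. The electrophilic carbenoid may be diverted before cyclopropanation, either by attack of the electron-rich silyl dienol ether through its oxygen-bearing alkene (zwitterion formation, silyl transfer) or by self-reaction of the cyclopentadienyl diazo ester. The Cope step at the hindered C6 terminus may also stall. Fallback, setting out from 15 and 6 and returning at 23: O-acylation of the potassium dienolate of 15 (KN(SiMe3)2, THF, −78 °C, then pivaloyl chloride) would give the less nucleophilic dienyl pivalate F1, a diene class that is less prone to zwitterionic side reactions. The same dirhodium-catalysed reaction with 6 should give bicyclic pivalate F2. Excess i-Bu2AlH would cleave both esters to diol F3. The sulfonyl hydrazide Mitsunobu/retro-ene sequence of step 14, selective for the primary allylic alcohol, would then pass through hydrazide F4 and diazene F5 and give 23 directly, without the separate desilylation.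

Step 14. Hydrogen may be delivered to the wrong face of C7 (trans ring fusion), or the Mitsunobu displacement at the congested dienylic alcohol may give way to elimination. Fallback, from 19 back to 22: methyl chloroformate and pyridine would give allylic carbonate F6. Palladium-catalysed formate hydrogenolysis (Pd(OAc)2, n-Bu3P, HCO2NH4, THF, 40 °C) should then transfer hydride from the metal, bound on the convex face, to the more substituted allyl terminus C7 and give the exocyclic alkene 22 by an inner-sphere mechanism instead of a sigmatropic one.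

Step 17. Protonation of the copper enolate may occur on the concave face and give the C4 epimer, or 1,2-reduction may compete. Fallback, from 24 back to 25: the kinetic protonation is replaced by thermodynamic control. The epimeric ketone F7 (or a mixture with 25) is equilibrated through its enol with a catalytic amine base (DBU, toluene, 0 °C), which should favour the α,α′-cis ketone 25. Exposure is kept short, since the C6 centre and the β-silyloxy group are also base-sensitive.

**Further compounds**

F1 | step 12 | (1Z)-2-[(2R,4R)-4-(TBS-oxy)-6-methylhept-5-en-2-yl]buta-1,3-dien-1-yl 2,2-dimethylpropanoate | C=C/C(=C/OC(=O)C(C)(C)C)[C@H](C)C[C@H](C=C(C)C)O[Si](C)(C)C(C)(C)C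
F2 | step 12 | bicyclic dienoate with 5-O-pivaloyl in place of 5-OTES | COC(=O)C1=C2C=C[C@](C)(O[Si](C)(C)C(C)(C)C)[C@H]2[C@@H](OC(=O)C(C)(C)C)C([C@H](C)C[C@H](C=C(C)C)O[Si](C)(C)C(C)(C)C)=CC1
F3 | step 12 | diol (C16 = CH2OH, 5-OH) | OCC1=C2C=C[C@](C)(O[Si](C)(C)C(C)(C)C)[C@H]2[C@@H](O)C([C@H](C)C[C@H](C=C(C)C)O[Si](C)(C)C(C)(C)C)=CC1
F4 | step 12 | N-allyl-N-(2-nitrobenzenesulfonyl)hydrazine from F3 | NN(CC1=C2C=C[C@](C)(O[Si](C)(C)C(C)(C)C)[C@H]2[C@@H](O)C([C@H](C)C[C@H](C=C(C)C)O[Si](C)(C)C(C)(C)C)=CC1)S(=O)(=O)c1ccccc1[N+](=O)[O-]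
F5 | step 12 | allylic diazene from F4 | N=NCC1=C2C=C[C@](C)(O[Si](C)(C)C(C)(C)C)[C@H]2[C@@H](O)C([C@H](C)C[C@H](C=C(C)C)O[Si](C)(C)C(C)(C)C)=CC1
F6 | step 14 | allylic methyl carbonate of 19 | COC(=O)OCC1=C2C=C[C@](C)(O[Si](C)(C)C(C)(C)C)[C@H]2[C@@H](O[Si](CC)(CC)CC)C([C@H](C)C[C@H](C=C(C)C)O[Si](C)(C)C(C)(C)C)=CC1
F7 | step 17 | C4 epimer of ketone 25 | C=C1CC[C@@H]([C@H](C)C[C@H](C=C(C)C)O[Si](C)(C)C(C)(C)C)C(=O)[C@H]2[C@@H]1C=C[C@]2(C)O[Si](C)(C)C(C)(C)C
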